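**Plan**

- Numbering: each half is numbered like a drimane (ring A = C1–C5 and C10, ring B = C5–C10, C11 and C11' are the two linker carbons; primes mark the second half).
- Retrosynthesis: the C2-symmetric target is cut at C11'–C9' (sp3–sp2 coupling) and at C9–C11 (vinylation), so both halves come from one enol triflate 9 and one ketone 7; ring A of 7 is then cut at C1–C10 and C4–C5.
- Enabling feature: ring B with its methyl groups on C8 and C10 and an oxygen on C9 is the skeleton of 2,6-dimethylbenzoquinone, and C1–C4 with the gem-dimethyl carbon C4 is 4-methylpenta-1,3-diene, so one [4+2] cycloaddition assembles all 14 carbons of a half.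
- Forward: ring B is bought as the quinone, ring A is closed in step 1, the C6 oxygen and the three alkenes are removed (steps 2–4), the C9 ketone becomes triflate 9 (step 5), one portion of 9 is vinylated (step 6) and, after hydroboration, joined to a second portion of 9 (step 7).
- Stereochemistry: C10 is set by the chiral oxazaborolidinium catalyst in step 1; C5 is erased in step 2 and reset trans by hydrogenation opposite the C10 methyl in step 4; both halves derive from 9, so the homochiral dimer needs no further stereochemical event.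

Key step: step 1

Assumption: the (R)-configured catalyst is taken to deliver the diene to the face of C10 that leads to the (10S) series; should the adduct prove antipodal, the (S)-catalyst is used and nothing else changes.

**Step 1**
Reactants: 1 2,6-dimethyl-1,4-benzoquinone; 2 4-methylpenta-1,3-diene
Product: 3 (4aR,8aS)-2,5,5,8a-tetramethyl-4a,5,8,8a-tetrahydronaphthalene-1,4-dione (cis-fused; C10 methyl and C5–H on the same face)
Conditions: 2 (5 equiv), (3aR)-1-(2-methylphenyl)-3,3-diphenyltetrahydro-1H,3H-pyrrolo[1,2-c][1,3,2]oxazaborole (20 mol%), Tf2NH (18 mol%), CH2Cl2, −78 → −20 °C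
Reagents that add atoms: none
Why: The Tf2NH-activated oxazaborolidine binds the quinone carbonyl that lies between the two ring CH groups (the later C6=O), which polarises the adjacent C5=C10 bond so that the methyl-bearing β-carbon C10 is attacked first by the unsubstituted CH2 terminus of 2, while the developing tertiary allyl cation at the CMe2 terminus closes onto the enolate carbon C5 in one concerted but highly asynchronous [4+2] event. The closest known reaction type is the oxazaborolidinium-catalysed enantioselective Diels–Alder reaction of 2,6-dialkylbenzoquinones with acyclic 1,3-dienes, here stretched to a diene that carries a cis substituent at one terminus. Ring A is closed by intermolecular [4+2] annulation across the C5=C10 edge of ring B, which forms C1–C10 and C4–C5 suprafacially and therefore gives the cis ring fusion. C10 is controlled by the catalyst, whose aryl group covers one face of the bound enone so that the diene adds to the open face, and C5 is tied to C10 by the suprafacial addition (it is erased in step 2 and reset in step 4). The step needs regioselectivity (CH2 to C10 and CMe2 to C5) and face selectivity at C10; the former is secured by the match between the most electrophilic enone carbon and the most nucleophilic diene terminus and by the fact that the other orientation would join two fully substituted carbons, the latter by the twofold symmetry of 1, which makes the two ways of binding the unhindered carbonyl lead to the same enantiomer. Endo/exo selectivity is irrelevant because neither diene terminus becomes a stereocentre.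

**Step 2**
Reactants: 3 (4aR,8aS)-2,5,5,8a-tetramethyl-4a,5,8,8a-tetrahydronaphthalene-1,4-dione
Product: 5 (4aS)-3,4a,8,8-tetramethyl-4-oxo-4,4a,5,8-tetrahydronaphthalen-1-yl trifluoromethanesulfonate (C6 dienyl triflate; double bonds C5=C6 and C7=C8), via potassium dienolate 4 (not isolated)
Conditions: KN(SiMe3)2 (1.1 equiv), THF, −78 °C; then PhNTf2 (1.2 equiv), −78 → 0 °C
Reagents that add atoms: N-phenylbis(trifluoromethanesulfonimide), O=S(=O)(N(c1ccccc1)S(=O)(=O)C(F)(F)F)C(F)(F)F
Why: C5–H is the only sp3 α-hydrogen of either carbonyl (C10 is quaternary, C7 and C8 are alkene carbons), so kinetic deprotonation should give the C5=C6 dienolate alone, and its O-sulfonylation (enol triflate formation) turns the C6 oxygen into a leaving group while deliberately erasing the cis C5 centre.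

**Step 3**
Reactants: 5 (4aS)-3,4a,8,8-tetramethyl-4-oxo-4,4a,5,8-tetrahydronaphthalen-1-yl trifluoromethanesulfonate
Product: 6 (8aS)-2,5,5,8a-tetramethyl-8,8a-dihydronaphthalen-1(5H)-one (linear dienone C9=O/C7=C8/C5=C6 plus the ring A alkene C2=C3)
Conditions: Pd(OAc)2 (5 mol%), PPh3 (10 mol%), HCO2H (2 equiv), Bu3N (3 equiv), DMF, 60 °C
Reagents that add atoms: none
Why: Palladium-catalysed formate reduction of an enol triflate (oxidative addition of the C6–O bond to zerovalent palladium, triflate–formate exchange, loss of CO2, C–H reductive elimination) should replace the triflate by hydrogen without touching the alkenes or the hindered C9 ketone; no stereocentre is formed.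

**Step 4**
Reactants: 6 (8aS)-2,5,5,8a-tetramethyl-8,8a-dihydronaphthalen-1(5H)-one
Product: 7 (4aS,8aS)-2,5,5,8a-tetramethyloctahydronaphthalen-1(2H)-one (trans-fused; both epimers at the methyl-bearing C8)
Conditions: H2 (3 atm), 10% Pd/C, EtOAc, rt
Reagents that add atoms: none
Why: Heterogeneous catalytic hydrogenation should saturate C2=C3, C7=C8 and C5=C6, with hydrogen reaching C5 from the α face because the β face is covered by the C10 methyl and the axial C4 methyl (the usual course for 5,6-alkenes of 4,4,10-trimethyl decalin systems), which sets the trans ring fusion (5S), while the configuration at C8 does not matter since that carbon becomes sp2 in step 5.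

**Step 5**
Reactants: 7 (4aS,8aS)-2,5,5,8a-tetramethyloctahydronaphthalen-1(2H)-one
Product: 9 (4aS,8aS)-2,5,5,8a-tetramethyl-3,4,4a,5,6,7,8,8a-octahydronaphthalen-1-yl trifluoromethanesulfonate, via lithium enolate 8 (not isolated)
Conditions: LiN(iPr)2 (1.3 equiv), THF, −78 → 0 °C; then PhNTf2 (1.3 equiv), 0 °C → rt
Reagents that add atoms: N-phenylbis(trifluoromethanesulfonimide), O=S(=O)(N(c1ccccc1)S(=O)(=O)C(F)(F)F)C(F)(F)F
Why: C8–H is the only α-hydrogen of the C9 ketone (C10 is quaternary), so deprotonation can give only the C8=C9 enolate, and its O-sulfonylation (enol triflate formation, well known for 2,2,6-trisubstituted cyclohexanones) fixes the tetrasubstituted alkene of the target; C5 and C10 are not touched.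

**Step 6**
Reactants: 9 (4aS,8aS)-2,5,5,8a-tetramethyl-3,4,4a,5,6,7,8,8a-octahydronaphthalen-1-yl trifluoromethanesulfonate
Product: 10 (4aS,8aS)-1-ethenyl-2,5,5,8a-tetramethyl-3,4,4a,5,6,7,8,8a-octahydronaphthalene
Conditions: CH2=CHSnBu3 (1.5 equiv), Pd(PPh3)4 (5 mol%), LiCl (3 equiv), THF, 65 °C
Reagents that add atoms: tributyl(vinyl)stannane, C=C[Sn](CCCC)(CCCC)CCCC
Why: Stille coupling of an alkenyl triflate with a vinylstannane (LiCl-assisted transmetalation) should form C9–C11 and is well established for 2,6,6-trisubstituted cyclohexenyl triflates; no stereocentre is involved.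

**Step 7**
Reactants: 10 (4aS,8aS)-1-ethenyl-2,5,5,8a-tetramethyl-3,4,4a,5,6,7,8,8a-octahydronaphthalene; 9 (4aS,8aS)-2,5,5,8a-tetramethyl-3,4,4a,5,6,7,8,8a-octahydronaphthalen-1-yl trifluoromethanesulfonate
Product: 12 1,2-bis[(4aS,8aS)-2,5,5,8a-tetramethyl-3,4,4a,5,6,7,8,8a-octahydronaphthalen-1-yl]ethane (target), via alkyl-9-BBN borane 11 (not isolated)
Conditions: 9-BBN (1.2 equiv), THF, 0 °C → rt; then 9 (1.0 equiv), PdCl2(dppf) (10 mol%), 3 M aq. K3PO4 (3 equiv), DMF, 60 °C
Reagents that add atoms: none
Why: 9-BBN should add only to the terminal vinyl carbon of 10 (the tetrasubstituted ring alkene is inert), and the primary alkylborane then transfers its alkyl group to the alkenylpalladium species formed from 9 in a B-alkyl Suzuki–Miyaura coupling, which forms C11'–C9' without creating or disturbing any stereocentre.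

**Compound list**
1 | 2,6-dimethyl-1,4-benzoquinone | CC1=CC(=O)C=C(C)C1=O | starting material
2 | 4-methylpenta-1,3-diene | C=CC=C(C)C | starting material
3 | (4aR,8aS)-2,5,5,8a-tetramethyl-4a,5,8,8a-tetrahydronaphthalene-1,4-dione (cis-fused) | O=C1C(C)=CC(=O)[C@@H]2C(C)(C)C=CC[C@]12C | intermediate
4 | potassium (4aS)-3,4a,8,8-tetramethyl-4-oxo-4,4a,5,8-tetrahydronaphthalen-1-olate | O=C1C(C)=CC([O-])=C2C(C)(C)C=CC[C@]12C.[K+] | intermediate
5 | (4aS)-3,4a,8,8-tetramethyl-4-oxo-4,4a,5,8-tetrahydronaphthalen-1-yl trifluoromethanesulfonate | O=C1C(C)=CC(OS(=O)(=O)C(F)(F)F)=C2C(C)(C)C=CC[C@]12C | intermediate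
6 | (8aS)-2,5,5,8a-tetramethyl-8,8a-dihydronaphthalen-1(5H)-one | O=C1C(C)=CC=C2C(C)(C)C=CC[C@]12C | intermediate
7 | (4aS,8aS)-2,5,5,8a-tetramethyloctahydronaphthalen-1(2H)-one (trans-fused; both C8 epimers, centre left open) | CC1C(=O)[C@@]2(C)CCCC(C)(C)[C@@H]2CC1 | intermediate
8 | lithium (4aS,8aS)-2,5,5,8a-tetramethyl-3,4,4a,5,6,7,8,8a-octahydronaphthalen-1-olate | [Li+].CC1=C([O-])[C@@]2(C)CCCC(C)(C)[C@@H]2CC1 | intermediate
9 | (4aS,8aS)-2,5,5,8a-tetramethyl-3,4,4a,5,6,7,8,8a-octahydronaphthalen-1-yl trifluoromethanesulfonate | CC1=C(OS(=O)(=O)C(F)(F)F)[C@@]2(C)CCCC(C)(C)[C@@H]2CC1 | intermediate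
10 | (4aS,8aS)-1-ethenyl-2,5,5,8a-tetramethyl-3,4,4a,5,6,7,8,8a-octahydronaphthalene | CC1=C(C=C)[C@@]2(C)CCCC(C)(C)[C@@H]2CC1 | intermediate
11 | 9-{2-[(4aS,8aS)-2,5,5,8a-tetramethyl-3,4,4a,5,6,7,8,8a-octahydronaphthalen-1-yl]ethyl}-9-borabicyclo[3.3.1]nonane | CC1=C(CCB2C3CCCC2CCC3)[C@@]2(C)CCCC(C)(C)[C@@H]2CC1 | intermediate
12 | 1,2-bis[(4aS,8aS)-2,5,5,8a-tetramethyl-3,4,4a,5,6,7,8,8a-octahydronaphthalen-1-yl]ethane | CC1=C(CCC2=C(C)CC[C@H]3C(C)(C)CCC[C@]23C)[C@@]2(C)CCCC(C)(C)[C@@H]2CC1 | target

**Step count**
Total: 7 steps. Longest linear sequence: 7 steps (1 → 3 → 5 → 6 → 7 → 9 → 10 → 12); triflate 9 enters twice, in steps 6 and 7.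

**Steps most likely to fail**

Step 1. What may go wrong: the cis-methyl group at the CMe2 terminus keeps the diene out of the s-cis geometry. Closure of C4–C5 may then lag behind the first bond, and the polar pathway may divert to open-chain alkylation of the quinone, to diene oligomerisation, or to an adduct of low enantiomeric purity. Fallback (sets out from 1, returns at 6): the diene is made far more nucleophilic by a 2-silyloxy group, which is later removed as a second triflate. Mesityl oxide with iPr3SiOTf/Et3N (CH2Cl2, 0 °C) should give triisopropyl[(4-methylpenta-1,3-dien-2-yl)oxy]silane F1. Under the catalyst of step 1 this should add to 1 in the same orientation (its CH2 terminus is the enol ether β-carbon), forming the same two bonds, to give (4aR,8aS)-2,5,5,8a-tetramethyl-7-(triisopropylsilyloxy)-4a,5,8,8a-tetrahydronaphthalene-1,4-dione F2. KN(SiMe3)2/PhNTf2 as in step 2 should convert it into (4aS)-3,4a,8,8-tetramethyl-4-oxo-6-(triisopropylsilyloxy)-4,4a,5,8-tetrahydronaphthalen-1-yl trifluoromethanesulfonate F3. CsF/PhNTf2 in DME should then exchange the silyl group for a triflate to give (4aS)-3,4a,8,8-tetramethyl-4-oxo-4,4a,5,8-tetrahydronaphthalene-1,6-diyl bis(trifluoromethanesulfonate) F4. The formate reduction of step 3, run with doubled amounts, should remove both triflates and deliver 6.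

Step 4. What may go wrong: the nearly flat dienone may bind the catalyst surface by its β face, so that hydrogen reaches C5 from the side of the C10 methyl and the cis-decalin forms; alternatively the hindered C5=C6 bond may resist reduction. Fallback (sets out from 6, returns at 7): C5 is set by protonation instead of surface delivery. Dissolving-metal reduction of 6 (Li, NH3/THF, t-BuOH 1 equiv, −78 °C; NH4Cl) should add hydrogen to the δ-carbon C5 perpendicular to the dienolate and opposite the two β-methyl groups, the trans outcome typical of such reductions of octalones. Brief NaOMe/MeOH treatment should bring the remaining ring B alkene into conjugation and give (4aS,8aS)-2,5,5,8a-tetramethyl-4a,5,8,8a-tetrahydronaphthalen-1(4H)-one F5. Hydrogenation (H2, 10% Pd/C, EtOAc) then saturates C2=C3 and C7=C8, neither of which can affect C5, and returns the route to 7.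

Step 7. What may go wrong: oxidative addition and transmetalation at the triflate carbon, flanked by the quaternary C10 and the methyl-bearing C8, may be slow, so that protodeboronation or β-hydride elimination of the alkyl group, or hydrolysis of the triflate, take over. Fallback (sets out from 9, returns at 12): the linker is introduced as a sterically undemanding alkyne and reduced at the end. Sonogashira coupling of 9 with ethynyltrimethylsilane (PdCl2(PPh3)2, CuI, Et3N, DMF, 60 °C) should give trimethyl{[(4aS,8aS)-2,5,5,8a-tetramethyl-3,4,4a,5,6,7,8,8a-octahydronaphthalen-1-yl]ethynyl}silane F6. K2CO3/MeOH should release (4aS,8aS)-1-ethynyl-2,5,5,8a-tetramethyl-3,4,4a,5,6,7,8,8a-octahydronaphthalene F7. A second Sonogashira coupling with 9 should give 1,2-bis[(4aS,8aS)-2,5,5,8a-tetramethyl-3,4,4a,5,6,7,8,8a-octahydronaphthalen-1-yl]ethyne F8. Diimide (2-nitrobenzenesulfonylhydrazide, Et3N, CH2Cl2, rt, in excess) should reduce the triple bond to CH2–CH2 and leave the two tetrasubstituted alkenes alone, giving 12.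

**Further compounds**
F1 | step 1 | triisopropyl[(4-methylpenta-1,3-dien-2-yl)oxy]silane | C=C(O[Si](C(C)C)(C(C)C)C(C)C)C=C(C)C
F2 | step 1 | (4aR,8aS)-2,5,5,8a-tetramethyl-7-(triisopropylsilyloxy)-4a,5,8,8a-tetrahydronaphthalene-1,4-dione | O=C1C(C)=CC(=O)[C@@H]2C(C)(C)C=C(O[Si](C(C)C)(C(C)C)C(C)C)C[C@]12C
F3 | step 1 | (4aS)-3,4a,8,8-tetramethyl-4-oxo-6-(triisopropylsilyloxy)-4,4a,5,8-tetrahydronaphthalen-1-yl trifluoromethanesulfonate | O=C1C(C)=CC(OS(=O)(=O)C(F)(F)F)=C2C(C)(C)C=C(O[Si](C(C)C)(C(C)C)C(C)C)C[C@]12C
F4 | step 1 | (4aS)-3,4a,8,8-tetramethyl-4-oxo-4,4a,5,8-tetrahydronaphthalene-1,6-diyl bis(trifluoromethanesulfonate) | O=C1C(C)=CC(OS(=O)(=O)C(F)(F)F)=C2C(C)(C)C=C(OS(=O)(=O)C(F)(F)F)C[C@]12C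
F5 | step 4 | (4aS,8aS)-2,5,5,8a-tetramethyl-4a,5,8,8a-tetrahydronaphthalen-1(4H)-one | O=C1C(C)=CC[C@H]2C(C)(C)C=CC[C@]12C
F6 | step 7 | trimethyl{[(4aS,8aS)-2,5,5,8a-tetramethyl-3,4,4a,5,6,7,8,8a-octahydronaphthalen-1-yl]ethynyl}silane | CC1=C(C#C[Si](C)(C)C)[C@@]2(C)CCCC(C)(C)[C@@H]2CC1
F7 | step 7 | (4aS,8aS)-1-ethynyl-2,5,5,8a-tetramethyl-3,4,4a,5,6,7,8,8a-octahydronaphthalene | CC1=C(C#C)[C@@]2(C)CCCC(C)(C)[C@@H]2CC1
F8 | step 7 | 1,2-bis[(4aS,8aS)-2,5,5,8a-tetramethyl-3,4,4a,5,6,7,8,8a-octahydronaphthalen-1-yl]ethyne | CC1=C(C#CC2=C(C)CC[C@H]3C(C)(C)CCC[C@]23C)[C@@]2(C)CCCC(C)(C)[C@@H]2CC1
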